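**Plan**
1. Numbering (germacrane): carbocycle C1–C10, lactone C6–O–C12(=O)–C11(=C13H2), ester on O8, ether bridge C3–O–C10. Cuts, in order: the acetate and the O8–acyl bond; the hemiketal O–C3 bond; C2–C3 and C3–C4 (C3 goes back to carbon monoxide); C7–C8; the butenolide C7=C11 and O6–C12 bonds.
2. Enabling feature: C3 lies between two alkenyl carbons (C2 of the cis C1=C2, C4 of the Z C4=C5) and 1,4 to the tertiary oxygen on C10 across the cis alkene. The 2,5-dihydrofuran-2-ol ring is therefore the closed form of a cis-γ-hydroxy dienone whose carbonyl can be delivered as CO between an alkenyl iodide and an alkenylstannane.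
3. Forward: the lactone ring arises first as a butenolide (steps 1–5); C7–C8 union gives the α-methylene lactone (16); esterification (17); then one operation closes the 10-membered carbocycle and, last, the dihydrofuranol ring (18); silyl-to-acetyl exchange ends the route (19–20).
4. Stereocenters: C6 from a lipase resolution, C10 from a Sharpless epoxidation, C7 by attack anti to the C6 substituent, C8 by chair allylation followed by Mitsunobu inversion, C3 dictated by C10 through the oxygen bridge.
5. Alkenes: Z-C4=C5 by trans-hydroalumination/iodination, cis-C1=C2 by diimide reduction of an iodoalkyne, side-chain Z by α-iodination of crotonaldehyde and retentive carbonylation.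

Key step: step 18

Remark: the zinc allylation of step 16 is taken to run through the closed chair transition state (7,8-anti adduct); the other outcome is dealt with under the risky steps.

**Route**

Step 1
Reactants: 1 acrolein; 2 prop-1-yn-1-ylmagnesium bromide
Product: 3 rac-hex-1-en-4-yn-3-ol
Conditions: THF, −78 to 0 °C; saturated aq NH4Cl
Reagents that add atoms: none
Why: 1,2-addition of the alkynyl Grignard reagent to the aldehyde carbonyl of the enal should give the racemic carbinol, no stereocontrol being needed at this stage.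

Step 2
Reactants: 3 rac-hex-1-en-4-yn-3-ol
Product: 5 rac-(2Z)-2-iodohexa-2,5-dien-4-ol, via cyclic alkenylalanate 4 (not isolated)
Conditions: NaAlH2(OCH2CH2OMe)2 (Red-Al), THF, 0 °C to rt; EtOAc; iodine, THF, −78 to 0 °C
Reagents that add atoms: iodine [I][I]
Why: hydroxyl-directed trans-hydroalumination of the propargylic alcohol places aluminium on the distal alkyne carbon in the five-membered alanate 4, and iodinolysis with retention should give the Z γ-iodo allylic alcohol (iodine cis to the carbinol carbon), which is the C4=C5 geometry of the target.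

Step 3
Reactants: 5 rac-(2Z)-2-iodohexa-2,5-dien-4-ol
Product: 6 (2Z,4S)-2-iodohexa-2,5-dien-4-ol
Conditions: immobilized Candida antarctica lipase B (Novozym 435), vinyl acetate, hexane, 30 °C, run past half conversion; chromatography
Reagents that add atoms: none
Why: lipase kinetic resolution by transesterification, in which by the Kazlauskas rule the (R)-enantiomer (large iodoalkenyl, medium vinyl) should be acetylated, leaving the (S)-alcohol that carries the C6 configuration.

Step 4
Reactants: 6 (2Z,4S)-2-iodohexa-2,5-dien-4-ol; 7 2-(bromomethyl)prop-2-enoic acid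
Product: 8 (2Z,4S)-2-iodohexa-2,5-dien-4-yl 2-(bromomethyl)prop-2-enoate
Conditions: N,N'-dicyclohexylcarbodiimide, DMAP (5 mol %), CH2Cl2, −20 to 0 °C
Reagents that add atoms: none
Why: Steglich esterification at low temperature with only catalytic DMAP should acylate the secondary alcohol without displacing the allylic bromide.

Step 5
Reactants: 8 (2Z,4S)-2-iodohexa-2,5-dien-4-yl 2-(bromomethyl)prop-2-enoate
Product: 9 (5S)-3-(bromomethyl)-5-[(1Z)-2-iodoprop-1-en-1-yl]furan-2(5H)-one
Conditions: second-generation Grubbs catalyst RuCl2(=CHPh)(H2IMes)(PCy3) (5 mol %), toluene (0.01 M), 80 °C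
Reagents that add atoms: none
Why: ring-closing metathesis that starts at the monosubstituted vinyl group and closes onto the acrylate should give the butenolide with loss of ethylene, the trisubstituted alkenyl iodide being too hindered and electron-poor to take part.

Step 6
Reactants: 10 (2E)-3-methylpent-2-en-4-yn-1-ol
Product: 11 [(2S,3S)-3-ethynyl-3-methyloxiran-2-yl]methanol
Conditions: Ti(OiPr)4 (10 mol %), L-(+)-diethyl tartrate (12 mol %), t-BuOOH, 4 Å molecular sieves, CH2Cl2, −20 °C
Reagents that add atoms: tert-butyl hydroperoxide CC(C)(C)OO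
Why: Sharpless asymmetric epoxidation of the E trisubstituted allylic alcohol, in which L-(+)-tartrate directs oxygen to the face that gives the (2S,3S)-epoxide and so fixes the tertiary C–O stereocenter (later C10).

Step 7
Reactants: 11 [(2S,3S)-3-ethynyl-3-methyloxiran-2-yl]methanol
Product: 12 (3R)-3-methylpent-4-yne-1,3-diol
Conditions: NaAlH2(OCH2CH2OMe)2 (1.1 equiv), THF, −20 to 0 °C; aq Rochelle salt
Reagents that add atoms: none
Why: the alkoxide-bound aluminium hydride delivers hydride intramolecularly to C2 of the 2,3-epoxy alcohol (directed SN2 opening), so the tertiary C3–O bond is untouched and the 1,3-diol keeps the configuration of step 6, while the low temperature should spare the alkyne.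

Step 8
Reactants: 12 (3R)-3-methylpent-4-yne-1,3-diol
Product: 13 (3R)-5-iodo-3-methylpent-4-yne-1,3-diol
Conditions: N-iodosuccinimide, AgNO3 (10 mol %), acetone, rt
Reagents that add atoms: N-iodosuccinimide O=C1CCC(=O)N1I
Why: silver-catalysed electrophilic iodination of the terminal alkyne C–H, a reaction that tolerates free hydroxyl groups.

Step 9
Reactants: 13 (3R)-5-iodo-3-methylpent-4-yne-1,3-diol
Product: 14 (3R,4Z)-5-iodo-3-methylpent-4-ene-1,3-diol
Conditions: 2-nitrobenzenesulfonyl hydrazide, Et3N, THF/i-PrOH, rt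
Reagents that add atoms: none
Why: diimide released from the sulfonyl hydrazide adds H2 syn to the iodoalkyne and should stop at the cis-iodoalkene, which sets the cis C1=C2 geometry.

Step 10
Reactants: 14 (3R,4Z)-5-iodo-3-methylpent-4-ene-1,3-diol
Product: 15 (3R,4Z)-3-methyl-5-(trimethylstannyl)pent-4-ene-1,3-diol
Conditions: Me3SnSnMe3 (1.5 equiv), Pd(PPh3)4 (5 mol %), THF, 60 °C
Reagents that add atoms: hexamethylditin C[Sn](C)(C)[Sn](C)(C)C
Why: palladium-catalysed stannylation of the alkenyl iodide with the distannane (oxidative addition, Sn–Sn transmetalation, reductive elimination) proceeds with retention of the cis geometry and tolerates the free diol.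

Step 11
Reactants: 15 (3R,4Z)-3-methyl-5-(trimethylstannyl)pent-4-ene-1,3-diol
Product: 16 (3R,4Z)-3-hydroxy-3-methyl-5-(trimethylstannyl)pent-4-enal
Conditions: Dess–Martin periodinane (1.1 equiv), NaHCO3, CH2Cl2, 0 °C; used crude
Reagents that add atoms: none
Why: Dess–Martin oxidation converts the primary alcohol into the aldehyde while the tertiary alcohol cannot be oxidised, and the buffered medium should preserve the alkenylstannane.

Step 12
Reactants: 17 (2E)-but-2-enal (crotonaldehyde)
Product: 18 (2Z)-2-iodobut-2-enal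
Conditions: iodine, K2CO3, DMAP (20 mol %), THF/H2O, rt
Reagents that add atoms: iodine [I][I]
Why: amine-catalysed α-iodination of the enal (conjugate addition of DMAP, iodination of the enolate, elimination) should give the Z α-iodoenal, in which methyl and iodine are cis.

Step 13
Reactants: 18 (2Z)-2-iodobut-2-enal
Product: 19 (2Z)-2-iodobut-2-en-1-ol
Conditions: NaBH4, CeCl3·7H2O, MeOH, 0 °C
Reagents that add atoms: none
Why: Luche reduction gives clean 1,2-reduction of the enal without touching the alkenyl iodide or its geometry.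

Step 14
Reactants: 19 (2Z)-2-iodobut-2-en-1-ol
Product: 20 tert-butyl{[(2Z)-2-iodobut-2-en-1-yl]oxy}dimethylsilane
Conditions: t-BuMe2SiCl, imidazole, DMF, rt
Reagents that add atoms: tert-butyldimethylsilyl chloride CC(C)(C)[Si](C)(C)Cl
Why: standard silylation of the primary allylic alcohol, the silyl ether being chosen over the acetate because it is inert to phosphines and to zerovalent palladium in steps 15, 17 and 18.

Step 15
Reactants: 20 tert-butyl{[(2Z)-2-iodobut-2-en-1-yl]oxy}dimethylsilane
Product: 21 (2Z)-2-{[(tert-butyldimethylsilyl)oxy]methyl}but-2-enoic acid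
Conditions: Pd(OAc)2 (5 mol %), PPh3 (15 mol %), CO (1 atm), Et3N, DMF/H2O, 60 °C; citric acid work-up
Reagents that add atoms: carbon monoxide [C-]#[O+]; water O
Why: palladium-catalysed hydroxycarbonylation of the alkenyl iodide (oxidative addition, CO insertion, hydrolysis of the acylpalladium) replaces iodine by CO2H with retention, so carboxyl and methyl are cis as in the side chain of the target.

Step 16
Reactants: 9 (5S)-3-(bromomethyl)-5-[(1Z)-2-iodoprop-1-en-1-yl]furan-2(5H)-one; 16 (3R,4Z)-3-hydroxy-3-methyl-5-(trimethylstannyl)pent-4-enal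
Product: 22 (4R,5S)-4-[(1S,3R,4Z)-1,3-dihydroxy-3-methyl-5-(trimethylstannyl)pent-4-en-1-yl]-5-[(1Z)-2-iodoprop-1-en-1-yl]-3-methylideneoxolan-2-one
Conditions: Zn, THF/saturated aq NH4Cl, 0 °C to rt
Reagents that add atoms: none
Why: zinc Barbier allylation in which the allylzinc reacts at its γ-carbon (C7) through a closed chair transition state, anti to the C6 alkenyl group (trans lactone, 7R) and, because the allyl unit is locked in the butenolide ring with C6 trans to the CH2Zn carbon, with the aldehyde substituent equatorial to give the 7,8-anti (8S) alcohol while the α-methylene lactone is restored.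

Step 17
Reactants: 22 the (8S) allylation adduct; 21 (2Z)-2-{[(tert-butyldimethylsilyl)oxy]methyl}but-2-enoic acid
Product: 23 (1R,3R,4Z)-3-hydroxy-1-{(2S,3R)-2-[(1Z)-2-iodoprop-1-en-1-yl]-4-methylidene-5-oxooxolan-3-yl}-3-methyl-5-(trimethylstannyl)pent-4-en-1-yl (2Z)-2-{[(tert-butyldimethylsilyl)oxy]methyl}but-2-enoate
Conditions: PPh3, DIAD, toluene, 0 °C to rt
Reagents that add atoms: none
Why: Mitsunobu esterification of the secondary C8 alcohol (the tertiary C10 alcohol does not react) proceeds by SN2 displacement of the oxyphosphonium by the carboxylate and should invert C8 to the required (8R) ester.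

Step 18
Reactants: 23 the (8R) ester carrying the C4 alkenyl iodide and the C2 cis-alkenylstannane
Product: 25 (1Z,3R,4Z,6R,7R,8R,10R)-3,10-epoxy-3-hydroxygermacra-1,4,11(13)-trien-12,6-olid-8-yl (2Z)-2-{[(tert-butyldimethylsilyl)oxy]methyl}but-2-enoate, via hydroxy dienone 24 (not isolated)
Conditions: Pd2(dba)3 (10 mol %), AsPh3 (40 mol %), CO (3 atm), NMP, 50 °C, slow addition of 23 to a final 1 mM
Reagents that add atoms: carbon monoxide [C-]#[O+]
Why: Zerovalent palladium inserts into the C4–iodine bond, CO insertion gives the C3 acylpalladium, the cis-alkenylstannane transmetalates at C2 within the same molecule and reductive elimination forms C2–C3 with retention of both alkene geometries, giving the 10-membered (1Z,4Z)-dien-3-one 24. The closest known reaction type is the carbonylative Stille macrocyclization of an alkenyl halide with an alkenylstannane to a cross-conjugated macrocyclic dienone, joined here to the spontaneous hemiketalization of a cis-γ-hydroxy enone. The carbocycle closes by C–C reductive elimination from an 11-membered palladacycle under high dilution, and the dihydrofuran then closes by 5-exo-trig addition of the C10 hydroxyl to the C3 carbonyl, which is possible only because C1=C2 is cis. The new stereocenter C3 is controlled by C10, since the one-atom oxygen bridge can span the dihydrofuran only cis to the C4–C9 bridge and the reversible hemiketal leaves (3R) as the only closed form. The step needs CO insertion to outrun direct coupling (CO pressure and the weakly donating AsPh3; the direct product would be a 9-membered ring), ring closure to outrun oligomerization (slow addition), and capture of the acylpalladium by tin and not by oxygen (O8 is already acylated and the tertiary C10 hydroxyl could only give a 9-membered lactone).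

Step 19
Reactants: 25 the silyl-protected hemiketal
Product: 26 (1Z,3R,4Z,6R,7R,8R,10R)-3,10-epoxy-3-hydroxygermacra-1,4,11(13)-trien-12,6-olid-8-yl (2Z)-2-(hydroxymethyl)but-2-enoate
Conditions: HF·pyridine, pyridine, THF, 0 °C
Reagents that add atoms: none
Why: buffered fluoride cleavage of the primary silyl ether, to which the lactone, the ester and the tertiary hemiketal should be stable.

Step 20
Reactants: 26 the primary allylic alcohol
Product: 27 (1Z,3R,4Z,6R,7R,8R,10R)-3,10-epoxy-3-hydroxygermacra-1,4,11(13)-trien-12,6-olid-8-yl (2Z)-2-(acetoxymethyl)but-2-enoate (CNP0256971.1)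
Conditions: Ac2O, pyridine, CH2Cl2, 0 °C
Reagents that add atoms: acetic anhydride CC(=O)OC(C)=O
Why: acetylation of the primary allylic alcohol under mild conditions should leave the hindered tertiary hemiketal hydroxyl free and give the target.

**Compound list**

1 | acrolein (prop-2-enal) | C=CC=O | starting material
2 | prop-1-yn-1-ylmagnesium bromide | CC#C[Mg]Br | starting material
3 | rac-hex-1-en-4-yn-3-ol | C=CC(O)C#CC | intermediate
4 | sodium 2,2-bis(2-methoxyethoxy)-3-methyl-5-vinyl-2,5-dihydro-1,2-oxaluminol-2-uide (cyclic alkenylalanate, not isolated) | C=CC1O[Al-](OCCOC)(OCCOC)C(C)=C1.[Na+] | intermediate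
5 | rac-(2Z)-2-iodohexa-2,5-dien-4-ol | C=CC(O)/C=C(/C)I | intermediate
6 | (2Z,4S)-2-iodohexa-2,5-dien-4-ol | C=C[C@H](O)/C=C(/C)I | intermediate
7 | 2-(bromomethyl)prop-2-enoic acid | C=C(CBr)C(=O)O | starting material
8 | (2Z,4S)-2-iodohexa-2,5-dien-4-yl 2-(bromomethyl)prop-2-enoate | C=C[C@H](OC(=O)C(=C)CBr)/C=C(/C)I | intermediate
9 | (5S)-3-(bromomethyl)-5-[(1Z)-2-iodoprop-1-en-1-yl]furan-2(5H)-one | BrCC1=C[C@H](OC1=O)/C=C(/C)I | intermediate
10 | (2E)-3-methylpent-2-en-4-yn-1-ol | C#C/C(C)=C/CO | starting material
11 | [(2S,3S)-3-ethynyl-3-methyloxiran-2-yl]methanol | C#C[C@]1(C)O[C@H]1CO | intermediate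
12 | (3R)-3-methylpent-4-yne-1,3-diol | C#C[C@](C)(O)CCO | intermediate
13 | (3R)-5-iodo-3-methylpent-4-yne-1,3-diol | IC#C[C@](C)(O)CCO | intermediate
14 | (3R,4Z)-5-iodo-3-methylpent-4-ene-1,3-diol | I/C=C\[C@](C)(O)CCO | intermediate
15 | (3R,4Z)-3-methyl-5-(trimethylstannyl)pent-4-ene-1,3-diol | C[Sn](C)(C)/C=C\[C@](C)(O)CCO | intermediate
16 | (3R,4Z)-3-hydroxy-3-methyl-5-(trimethylstannyl)pent-4-enal | C[Sn](C)(C)/C=C\[C@](C)(O)CC=O | intermediate
17 | (2E)-but-2-enal (crotonaldehyde) | C/C=C/C=O | starting material
18 | (2Z)-2-iodobut-2-enal | C/C=C(\I)C=O | intermediate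
19 | (2Z)-2-iodobut-2-en-1-ol | C/C=C(\I)CO | intermediate
20 | tert-butyl{[(2Z)-2-iodobut-2-en-1-yl]oxy}dimethylsilane | C/C=C(\I)CO[Si](C)(C)C(C)(C)C | intermediate
21 | (2Z)-2-{[(tert-butyldimethylsilyl)oxy]methyl}but-2-enoic acid | C/C=C(\C(=O)O)CO[Si](C)(C)C(C)(C)C | intermediate
22 | (4R,5S)-4-[(1S,3R,4Z)-1,3-dihydroxy-3-methyl-5-(trimethylstannyl)pent-4-en-1-yl]-5-[(1Z)-2-iodoprop-1-en-1-yl]-3-methylideneoxolan-2-one (germacrane locants 6S,7R,8S,10R) | C=C1C(=O)O[C@H](/C=C(/C)I)[C@H]1[C@@H](O)C[C@@](C)(O)/C=C\[Sn](C)(C)C | intermediate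
23 | (1R,3R,4Z)-3-hydroxy-1-{(2S,3R)-2-[(1Z)-2-iodoprop-1-en-1-yl]-4-methylidene-5-oxooxolan-3-yl}-3-methyl-5-(trimethylstannyl)pent-4-en-1-yl (2Z)-2-{[(tert-butyldimethylsilyl)oxy]methyl}but-2-enoate (germacrane locants 6S,7R,8R,10R) | C=C1C(=O)O[C@H](/C=C(/C)I)[C@H]1[C@H](OC(=O)/C(=C\C)CO[Si](C)(C)C(C)(C)C)C[C@@](C)(O)/C=C\[Sn](C)(C)C | intermediate
24 | (1Z,4Z,6R,7R,8R,10R)-10-hydroxy-3-oxogermacra-1,4,11(13)-trien-12,6-olid-8-yl (2Z)-2-{[(tert-butyldimethylsilyl)oxy]methyl}but-2-enoate (not isolated) | C=C1C(=O)O[C@@H]2/C=C(/C)C(=O)/C=C\[C@](C)(O)C[C@@H](OC(=O)/C(=C\C)CO[Si](C)(C)C(C)(C)C)[C@@H]12 | intermediate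
25 | (1Z,3R,4Z,6R,7R,8R,10R)-3,10-epoxy-3-hydroxygermacra-1,4,11(13)-trien-12,6-olid-8-yl (2Z)-2-{[(tert-butyldimethylsilyl)oxy]methyl}but-2-enoate | C=C1C(=O)O[C@@H]2/C=C(/C)[C@@]3(O)C=C[C@@](C)(C[C@@H](OC(=O)/C(=C\C)CO[Si](C)(C)C(C)(C)C)[C@@H]12)O3 | intermediate
26 | (1Z,3R,4Z,6R,7R,8R,10R)-3,10-epoxy-3-hydroxygermacra-1,4,11(13)-trien-12,6-olid-8-yl (2Z)-2-(hydroxymethyl)but-2-enoate | C=C1C(=O)O[C@@H]2/C=C(/C)[C@@]3(O)C=C[C@@](C)(C[C@@H](OC(=O)/C(=C\C)CO)[C@@H]12)O3 | intermediate
27 | (1Z,3R,4Z,6R,7R,8R,10R)-3,10-epoxy-3-hydroxygermacra-1,4,11(13)-trien-12,6-olid-8-yl (2Z)-2-(acetoxymethyl)but-2-enoate | C=C1C(=O)O[C@@H]2/C=C(/C)[C@@]3(O)C=C[C@@](C)(C[C@@H](OC(=O)/C(=C\C)COC(C)=O)[C@@H]12)O3 | target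

**Count**

Total step count: 20. Longest linear sequence: 11 steps (10 to 27, steps 6–11 and 16–20).

**Steps most likely to fail**

Step 18. Intramolecular transmetalation and reductive elimination toward the strained (1Z,4Z)-dienone may be slow, so that intermolecular coupling to oligomers, protodestannylation or cis-to-trans isomerization of the alkenylstannane take over. The fallback builds the carbocycle as the less strained (1E,4Z)-dienone and closes the oxygen bridge photochemically. It sets out from 12. Palladium-catalysed syn-hydrostannation (Bu3SnH, PdCl2(PPh3)2, THF, 0 °C) should give (3R,4E)-3-methyl-5-(tributylstannyl)pent-4-ene-1,3-diol F1. Dess–Martin oxidation gives (3R,4E)-3-hydroxy-3-methyl-5-(tributylstannyl)pent-4-enal F2. Zinc allylation with 9 as in step 16 gives the (8S) trans-stannyl adduct F3, and Mitsunobu esterification with 21 as in step 17 gives the (8R) trans-stannyl ester F4. Carbonylative Stille macrocyclization under the conditions of step 18 then gives the (1E,4Z)-10-hydroxy-3-oxo dienone F5, which cannot form a hemiketal. Irradiation at 365 nm in degassed benzene, where only the dienone absorbs, isomerizes C1=C2, and the cis isomer is drained from the photoequilibrium as the hemiketal. This E-to-Z conversion with transannular trapping is known for 10-hydroxy-3-oxogermacra-1,4-dienolides. The fallback comes back to the route at 25.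

Step 17. The activated C8 oxyphosphonium may undergo E2 elimination toward C7=C8, or acyl transfer with retention, because the carbinol is flanked by the branched C7. The fallback separates activation from displacement. It sets out from 22. Chloromethanesulfonyl chloride and pyridine in CH2Cl2 at 0 °C should give the C8 chloromethanesulfonate of 22 F6, with the tertiary hydroxyl untouched. SN2 displacement with the caesium salt of 21 (21, Cs2CO3, 18-crown-6, toluene, 60 °C) inverts C8 and comes back to the route at 23.

Step 16. Closed and open transition states may compete in the aqueous zinc medium, so that the two faces of the aldehyde are attacked with low selectivity and C8 epimers result. The fallback makes the union stereoconvergent instead of stereoselective. It sets out from 9 and 16. The epimers are separated; the (8S) alcohol 22 goes on through step 17 with inversion. The (8R) epimer of 22 F7 is acylated with retention by 21 through its 2,4,6-trichlorobenzoyl mixed anhydride (2,4,6-trichlorobenzoyl chloride, Et3N, then DMAP, toluene, rt; Yamaguchi esterification). Both streams come back to the route at 23.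

**Further compounds**

F1 | step 18 | (3R,4E)-3-methyl-5-(tributylstannyl)pent-4-ene-1,3-diol | CCCC[Sn](CCCC)(CCCC)/C=C/[C@](C)(O)CCO
F2 | step 18 | (3R,4E)-3-hydroxy-3-methyl-5-(tributylstannyl)pent-4-enal | CCCC[Sn](CCCC)(CCCC)/C=C/[C@](C)(O)CC=O
F3 | step 18 | (4R,5S)-4-[(1S,3R,4E)-1,3-dihydroxy-3-methyl-5-(tributylstannyl)pent-4-en-1-yl]-5-[(1Z)-2-iodoprop-1-en-1-yl]-3-methylideneoxolan-2-one | C=C1C(=O)O[C@H](/C=C(/C)I)[C@H]1[C@@H](O)C[C@@](C)(O)/C=C/[Sn](CCCC)(CCCC)CCCC
F4 | step 18 | (1R,3R,4E)-3-hydroxy-1-{(2S,3R)-2-[(1Z)-2-iodoprop-1-en-1-yl]-4-methylidene-5-oxooxolan-3-yl}-3-methyl-5-(tributylstannyl)pent-4-en-1-yl (2Z)-2-{[(tert-butyldimethylsilyl)oxy]methyl}but-2-enoate | C=C1C(=O)O[C@H](/C=C(/C)I)[C@H]1[C@H](OC(=O)/C(=C\C)CO[Si](C)(C)C(C)(C)C)C[C@@](C)(O)/C=C/[Sn](CCCC)(CCCC)CCCC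
F5 | step 18 | (1E,4Z,6R,7R,8R,10R)-10-hydroxy-3-oxogermacra-1,4,11(13)-trien-12,6-olid-8-yl (2Z)-2-{[(tert-butyldimethylsilyl)oxy]methyl}but-2-enoate | C=C1C(=O)O[C@@H]2/C=C(/C)C(=O)/C=C/[C@](C)(O)C[C@@H](OC(=O)/C(=C\C)CO[Si](C)(C)C(C)(C)C)[C@@H]12
F6 | step 17 | C8 chloromethanesulfonate of 22 (configuration of 22 retained at all centers) | C=C1C(=O)O[C@H](/C=C(/C)I)[C@H]1[C@@H](OS(=O)(=O)CCl)C[C@@](C)(O)/C=C\[Sn](C)(C)C
F7 | step 16 | (4R,5S)-4-[(1R,3R,4Z)-1,3-dihydroxy-3-methyl-5-(trimethylstannyl)pent-4-en-1-yl]-5-[(1Z)-2-iodoprop-1-en-1-yl]-3-methylideneoxolan-2-one (C8 epimer of 22) | C=C1C(=O)O[C@H](/C=C(/C)I)[C@H]1[C@H](O)C[C@@](C)(O)/C=C\[Sn](C)(C)C
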